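**Plan**

- Retrosynthesis: the vinyl bromide goes back to the vinyl iodide. The secondary methyl on cyclopentane C2, which is cis to the aryl ring, goes back to the carbonyl carbon of a six-membered lactone closed by the phenol oxygen (a cis-fused cyclopenta[c]chromen-4-one), with a tert-butyl ester on the same carbon as a removable activator.
- The two cyclopentane bonds C1–C5 and C2–C3 (C1 = aryl-bearing quaternary carbon, C3 = bromomethylidene carbon) are then cut together, leaving a coumarin-3-carboxylate and 4-iodobut-1-yne.
- Enabling feature: the phenol oxygen ortho to C1 and the cis aryl/methyl relation at C1/C2 make the C1–C2 unit a masked coumarin C4=C3 bond. This electron-poor alkene accepts a carbon radical at C4 and returns a radical at C3 within reach of the alkyne.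
- Forward order: pyranone ring of the coumarin (esterification/Knoevenagel), cyclopentane by radical [3+2] annulation with iodine transfer, then decarboxylation, resolution, lactone carbonyl to CH3, and iodine to bromine.
- Stereochemistry: the cis ring fusion of the annulation product fixes C2 relative to C1. The E geometry comes from iodine transfer anti to the fully substituted ring-fusion carbon and is kept in the halogen exchange. The absolute configuration comes from separating the (S)-1-phenylethylamides of the racemic lactone.

Key step: step 2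

Assumption: compounds 1, 2, 5, 9 and 13 are taken as catalogue chemicals; compounds 6, 7 and 8 are racemates and are drawn and named as the enantiomer that leads to the target.

**Step 1**
Reactants: 1 1-(5-bromo-2-hydroxy-4-methylphenyl)ethan-1-one; 2 3-(tert-butoxy)-3-oxopropanoic acid (mono-tert-butyl malonate)
Product: 4 tert-butyl 6-bromo-4,7-dimethyl-2-oxo-2H-chromene-3-carboxylate, via aryl tert-butyl malonate 3 (not isolated)
Conditions: EDC·HCl (1.3 equiv), DMAP (0.1 equiv), CH2Cl2, 0 °C to rt; then DBU (0.3 equiv), rt to 40 °C
Reagents that add atoms: none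
Why: Steglich-type esterification of the phenol followed by intramolecular Knoevenagel condensation of the malonate CH2 with the ortho acetyl group, driven by formation of the conjugated coumarin; no stereocentre is formed.

**Step 2**
Reactants: 4 tert-butyl 6-bromo-4,7-dimethyl-2-oxo-2H-chromene-3-carboxylate; 5 4-iodobut-1-yne
Product: 6 racemic tert-butyl (3E,3aR,9bS)-8-bromo-3-(iodomethylidene)-7,9b-dimethyl-4-oxo-1,2,3,9b-tetrahydrocyclopenta[c]chromene-3a(4H)-carboxylate (cis-fused; lactone carbonyl cis to the aryl ring, iodine trans to C3a)
Conditions: 5 (4 equiv), Et3B (0.3 equiv, in portions), air, PhH (0.5 M in 4), 50 °C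
Reagents that add atoms: none
Why: Proposed new method: a radical chain in which the nucleophilic but-3-ynyl radical (iodine abstraction from 5 by an ethyl radical) adds to C4 of the doubly activated C3=C4 bond of 4 and makes the quaternary carbon, the tertiary malonyl-type radical at C3 then closes onto the tethered terminal alkyne, and the σ-vinyl radical takes iodine from a further molecule of 5 and so carries the chain. The closest known reaction types are the iodine-atom-transfer annulation of propargyl iodomalonates with alkenes and the tin-hydride-mediated [3+2] annulation of but-3-ynyl radicals with electron-poor alkenes; here the polarity of the atom-transfer version is inverted, which is viable because only the very reactive vinyl radical, not the stabilised adduct radical, has to abstract iodine. The one ring closed is the cyclopentane, by 5-exo-dig attack of the C3 radical, and because the butynyl tether on C4 can reach the neighbouring radical centre only from its own face the 6/5 fusion is cis, which sets C3a relative to C9b; C9b itself forms without facial bias, so 6 is racemic. The step needs attack at C4 rather than C3 (secured by the two carbonyl groups on C3, which make C4 the electrophilic terminus and the adduct a stabilised radical), cyclisation faster than loss of the adduct radical (secured by the absence of a hydrogen donor), and E geometry (iodine is delivered to the lobe of the rapidly inverting vinyl radical that points away from the fully substituted C3a, which is also the thermodynamic preference).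

**Step 3**
Reactants: 6 racemic tert-butyl (3E,3aR,9bS)-8-bromo-3-(iodomethylidene)-7,9b-dimethyl-4-oxo-1,2,3,9b-tetrahydrocyclopenta[c]chromene-3a(4H)-carboxylate
Product: 8 racemic (3E,3aR,9bR)-8-bromo-3-(iodomethylidene)-7,9b-dimethyl-2,3,3a,9b-tetrahydrocyclopenta[c]chromen-4(1H)-one (cis-fused lactone), via carboxylic acid 7 (not isolated)
Conditions: TFA/CH2Cl2 (1:4), rt; evaporate; PhMe, 100 °C
Reagents that add atoms: none
Why: acidolysis of the tert-butyl ester and thermal decarboxylation of the malonic-type half ester through the lactone enol, which is protonated at C3a on the face that keeps the 6/5 fusion cis, so that H ends cis to the C9b methyl group and the lactone carbonyl stays cis to the aryl ring.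

**Step 4**
Reactants: 8 racemic (3E,3aR,9bR)-8-bromo-3-(iodomethylidene)-7,9b-dimethyl-2,3,3a,9b-tetrahydrocyclopenta[c]chromen-4(1H)-one; 9 (S)-1-phenylethan-1-amine
Product: 10 (1R,2R,5E)-2-(5-bromo-2-hydroxy-4-methylphenyl)-5-(iodomethylidene)-2-methyl-N-[(1S)-1-phenylethyl]cyclopentane-1-carboxamide
Conditions: 9 (3 equiv), 2-hydroxypyridine (0.2 equiv), PhMe, 60 °C; separation of the two diastereomeric amides on SiO2
Reagents that add atoms: none
Why: aminolysis of the aryl lactone turns the two enantiomers of 8 into diastereomeric phenolic amides (classical resolution of a lactone through its 1-phenylethylamides), of which the (1R,2R) isomer, to be assigned by X-ray analysis against the known (S) centre, is carried on.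

**Step 5**
Reactants: 10 (1R,2R,5E)-2-(5-bromo-2-hydroxy-4-methylphenyl)-5-(iodomethylidene)-2-methyl-N-[(1S)-1-phenylethyl]cyclopentane-1-carboxamide
Product: 11 (3E,3aR,9bR)-8-bromo-3-(iodomethylidene)-7,9b-dimethyl-2,3,3a,9b-tetrahydrocyclopenta[c]chromen-4(1H)-one (single enantiomer of 8)
Conditions: TsOH·H2O (1.5 equiv), PhMe, 80 °C
Reagents that add atoms: none
Why: acid-promoted lactonisation of the ortho-hydroxyaryl amide, helped by the fully substituted benzylic carbon (gem-dialkyl effect) and by protonation of the leaving amine, which does not touch either stereocentre.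

**Step 6**
Reactants: 11 (3E,3aR,9bR)-8-bromo-3-(iodomethylidene)-7,9b-dimethyl-2,3,3a,9b-tetrahydrocyclopenta[c]chromen-4(1H)-one
Product: 12 (3E,3aR,9bR)-8-bromo-3-(iodomethylidene)-7,9b-dimethyl-1,2,3,3a,4,9b-hexahydrocyclopenta[c]chromen-4-ol (lactol, both anomers)
Conditions: DIBAL-H (i-Bu2AlH, 1.2 equiv), CH2Cl2, −78 °C; aq. Rochelle salt
Reagents that add atoms: none
Why: partial reduction of an aryl lactone, which stops at the aluminium hemiacetal at low temperature and gives the lactol on hydrolysis, with the vinyl iodide and aryl bromide inert and the new hemiacetal centre of no consequence.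

**Step 7**
Reactants: 12 (3E,3aR,9bR)-8-bromo-3-(iodomethylidene)-7,9b-dimethyl-1,2,3,3a,4,9b-hexahydrocyclopenta[c]chromen-4-ol; 13 4-methylbenzenesulfonohydrazide
Product: 15 4-bromo-2-[(1R,2R,3E)-3-(iodomethylidene)-1,2-dimethylcyclopentyl]-5-methylphenol, via tosylhydrazone 14 (not isolated)
Conditions: 13 (1.1 equiv), EtOH, rt; evaporate; catecholborane (3 equiv), CHCl3, 0 °C to rt; NaOAc·3H2O (5 equiv), 50 °C
Reagents that add atoms: none
Why: the lactol reacts through its open hydroxy-aldehyde form to the tosylhydrazone, and hydroboration of C=N followed by loss of sulfinate and N2 (the mild tosylhydrazone variant of the Wolff–Kishner reduction) turns CH=N into CH3 under non-basic, non-radical conditions that should leave the adjacent stereocentre, the vinyl iodide and the aryl bromide intact.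

**Step 8**
Reactants: 15 4-bromo-2-[(1R,2R,3E)-3-(iodomethylidene)-1,2-dimethylcyclopentyl]-5-methylphenol
Product: 16 4-bromo-2-[(1R,2R,3E)-3-(bromomethylidene)-1,2-dimethylcyclopentyl]-5-methylphenol (target)
Conditions: CuI (10 mol %), trans-N,N'-dimethylcyclohexane-1,2-diamine (20 mol %), Me4NBr (5 equiv), EtOH, 110 °C (sealed tube)
Reagents that add atoms: tetramethylammonium bromide, C[N+](C)(C)C.[Br-]
Why: copper-catalysed vinylic halogen exchange (Finkelstein type) replaces iodine by bromine with retention of alkene geometry, driven by the stronger C–Br bond and the excess of bromide, while the aryl bromide can only exchange degenerately and the phenol does not couple in the absence of base.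

**Compound list**

1 | 1-(5-bromo-2-hydroxy-4-methylphenyl)ethan-1-one | CC(=O)c1cc(Br)c(C)cc1O | starting material
2 | 3-(tert-butoxy)-3-oxopropanoic acid | CC(C)(C)OC(=O)CC(O)=O | starting material
3 | 2-acetyl-4-bromo-5-methylphenyl tert-butyl propanedioate (not isolated) | CC(=O)c1cc(Br)c(C)cc1OC(=O)CC(=O)OC(C)(C)C | intermediate
4 | tert-butyl 6-bromo-4,7-dimethyl-2-oxo-2H-chromene-3-carboxylate | Cc1cc2OC(=O)C(C(=O)OC(C)(C)C)=C(C)c2cc1Br | intermediate
5 | 4-iodobut-1-yne | C#CCCI | starting material
6 | racemic tert-butyl (3E,3aR,9bS)-8-bromo-3-(iodomethylidene)-7,9b-dimethyl-4-oxo-1,2,3,9b-tetrahydrocyclopenta[c]chromene-3a(4H)-carboxylate | Cc1cc2c(cc1Br)[C@]3(C)CC/C(=C\I)[C@]3(C(=O)OC(C)(C)C)C(=O)O2 | intermediate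
7 | racemic (3E,3aR,9bS)-8-bromo-3-(iodomethylidene)-7,9b-dimethyl-4-oxo-1,2,3,9b-tetrahydrocyclopenta[c]chromene-3a(4H)-carboxylic acid (not isolated) | Cc1cc2c(cc1Br)[C@]3(C)CC/C(=C\I)[C@]3(C(=O)O)C(=O)O2 | intermediate
8 | racemic (3E,3aR,9bR)-8-bromo-3-(iodomethylidene)-7,9b-dimethyl-2,3,3a,9b-tetrahydrocyclopenta[c]chromen-4(1H)-one | Cc1cc2c(cc1Br)[C@]3(C)CC/C(=C\I)[C@@H]3C(=O)O2 | intermediate
9 | (S)-1-phenylethan-1-amine | C[C@H](N)c1ccccc1 | starting material
10 | (1R,2R,5E)-2-(5-bromo-2-hydroxy-4-methylphenyl)-5-(iodomethylidene)-2-methyl-N-[(1S)-1-phenylethyl]cyclopentane-1-carboxamide | Cc1cc(O)c(cc1Br)[C@]2(C)CC/C(=C\I)[C@@H]2C(=O)N[C@@H](C)c1ccccc1 | intermediate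
11 | (3E,3aR,9bR)-8-bromo-3-(iodomethylidene)-7,9b-dimethyl-2,3,3a,9b-tetrahydrocyclopenta[c]chromen-4(1H)-one, single enantiomer | Cc1cc2c(cc1Br)[C@]3(C)CC/C(=C\I)[C@@H]3C(=O)O2 | intermediate
12 | (3E,3aR,9bR)-8-bromo-3-(iodomethylidene)-7,9b-dimethyl-1,2,3,3a,4,9b-hexahydrocyclopenta[c]chromen-4-ol, both anomers | Cc1cc2c(cc1Br)[C@]3(C)CC/C(=C\I)[C@@H]3C(O)O2 | intermediate
13 | 4-methylbenzenesulfonohydrazide | Cc1ccc(cc1)S(=O)(=O)NN | starting material
14 | N'-{[(1R,2R,5E)-2-(5-bromo-2-hydroxy-4-methylphenyl)-5-(iodomethylidene)-2-methylcyclopentyl]methylidene}-4-methylbenzenesulfonohydrazide (not isolated) | Cc1cc(O)c(cc1Br)[C@]2(C)CC/C(=C\I)[C@@H]2C=NNS(=O)(=O)c1ccc(C)cc1 | intermediate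
15 | 4-bromo-2-[(1R,2R,3E)-3-(iodomethylidene)-1,2-dimethylcyclopentyl]-5-methylphenol | Cc1cc(O)c([C@]2(C)CC/C(=C\I)[C@@H]2C)cc1Br | intermediate
16 | 4-bromo-2-[(1R,2R,3E)-3-(bromomethylidene)-1,2-dimethylcyclopentyl]-5-methylphenol | Cc1cc(O)c([C@]2(C)CC/C(=C\Br)[C@@H]2C)cc1Br | target

Total step count: 8. Longest linear sequence: 8 steps (1 to 16).

**Steps most likely to fail**

Step 2 (bears the label "Proposed new method:"). The chain may not be sustained, because addition of the primary radical to the tetrasubstituted C4 is slow and the but-3-ynyl radical can be lost by other paths; iodine transfer may also occur without full control of the alkene geometry. The fallback makes the same two bonds by known polar chemistry; it sets out from 4 and comes back to the route at 6. Copper-catalysed (CuBr·SMe2) conjugate addition of [4-(trimethylsilyl)but-3-yn-1-yl]magnesium bromide F1 (from commercial (4-bromobut-1-yn-1-yl)trimethylsilane and Mg) to 4 in THF at −40 °C should give tert-butyl 6-bromo-4,7-dimethyl-2-oxo-4-[4-(trimethylsilyl)but-3-yn-1-yl]-3,4-dihydro-2H-chromene-3-carboxylate F2. Buffered desilylation (TBAF/AcOH, THF, 0 °C) should give tert-butyl 6-bromo-4-(but-3-yn-1-yl)-4,7-dimethyl-2-oxo-3,4-dihydro-2H-chromene-3-carboxylate F3. Titanium-alkoxide-mediated iodocarbocyclisation of the malonate-type C3–H onto the alkyne (Ti(OtBu)4, I2, CH2Cl2, rt), known for 4-pentynylmalonates, is an anti addition that places iodine trans to C3a and should give racemic 6.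

Step 7. The carbon next to the hydrazone may epimerise through the ene-hydrazine tautomer, or the hydrazone may close onto the phenol to a cyclic N,O-aminal that resists hydroboration. The fallback avoids every enolisable carbonyl derivative; it sets out from 11, bypasses 12 and comes back at 15. Exhaustive hydrosilylation catalysed by B(C6F5)3 (Et3SiH, CH2Cl2, rt), the known reduction of an aliphatic ester carbonyl to CH3, should give {4-bromo-2-[(1R,2R,3E)-3-(iodomethylidene)-1,2-dimethylcyclopentyl]-5-methylphenoxy}triethylsilane F4, and TBAF (THF, 0 °C) should then release 15.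

Step 4. The diastereomeric amides may not be discriminated well enough on silica, or may relactonise in part on the column. The fallback is a physical resolution: racemic 8 would be separated directly into its enantiomers by preparative supercritical-fluid chromatography on a polysaccharide chiral stationary phase. It sets out from 8, comes back at 11 and makes no new compound F0.

**Further compounds**

F1 | step 2 | [4-(trimethylsilyl)but-3-yn-1-yl]magnesium bromide | C[Si](C)(C)C#CCC[Mg]Br
F2 | step 2 | tert-butyl 6-bromo-4,7-dimethyl-2-oxo-4-[4-(trimethylsilyl)but-3-yn-1-yl]-3,4-dihydro-2H-chromene-3-carboxylate (racemic, both C3 epimers) | Cc1cc2OC(=O)C(C(=O)OC(C)(C)C)C(C)(CCC#C[Si](C)(C)C)c2cc1Br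
F3 | step 2 | tert-butyl 6-bromo-4-(but-3-yn-1-yl)-4,7-dimethyl-2-oxo-3,4-dihydro-2H-chromene-3-carboxylate (racemic, both C3 epimers) | Cc1cc2OC(=O)C(C(=O)OC(C)(C)C)C(C)(CCC#C)c2cc1Br
F4 | step 7 | {4-bromo-2-[(1R,2R,3E)-3-(iodomethylidene)-1,2-dimethylcyclopentyl]-5-methylphenoxy}triethylsilane | Cc1cc(O[Si](CC)(CC)CC)c([C@]2(C)CC/C(=C\I)[C@@H]2C)cc1Br
F0 | step 4 | none | none
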